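All runs were computed with constants of no real substance; the scatter is artificial.

The chemist comparing these flasks wants one number from each: how much of the starting material ends as self-condensation product.

| flask | starting material | second substrate | free enzyme | remark | time |
|---|---|---|---|---|---|
| red | 0.020 M | 0.020 M | 2 µM | run made earlier |  |
| amber | 0.020 M | 0.028 M | 2 µM | run made earlier |  |
| ochre | 0.020 M | 0.044 M | 2 µM | run made earlier |  |
| Tuesday's | 0.020 M | 0.0200 M | 2.0 µM | everything together at the start | 1.5 h |
| Friday's | 0.020 M (fed, over 40 min) | 0.0200 M | 2.0 µM | all else is in the flask from the start; the feed brings no volume worth counting | 1.5 h |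
| Wednesday's | 0.020 M | 0.0200 M (fed, over 40 min) | 2.0 µM | all else is in the flask from the start; the feed brings no volume worth counting | 1.5 h |

| run | time / min | self-condensation product / % | target / % |
|---|---|---|---|
| red | 10.0 | 13.2 | 3.3 |
| red | 20.0 | 20.8 | 6.6 |
| red | 25.0 | 23.3 | 8.7 |
| red | 40.0 | 33.9 | 14.8 |
| red | 50.0 | 33.9 | 18.0 |
| amber | 4.00 | 6.1 | 0.7 |
| amber | 8.00 | 9.5 | 2.9 |
| amber | 12.0 | 15.1 | 4.9 |
| amber | 20.0 | 21.6 | 6.2 |
| amber | 30.0 | 26.7 | 13.8 |
| amber | 50.0 | 35.4 | 21.2 |
| ochre | 10.0 | 11.0 | 2.7 |
| ochre | 20.0 | 20.9 | 9.2 |
| ochre | 25.0 | 23.5 | 9.7 |
| ochre | 40.0 | 32.0 | 17.1 |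
| ochre | 50.0 | 32.9 | 22.6 |

(scatter of a reading: 1 percentage point)

- percentages count the starting material that a species holds: one self-condensation product counts as two
- the earlier runs were read with a standard deviation of 1 percentage point

- the flask that comes out highest in amount of self-condensation product, in percent of the starting material charged; "all alike" if 1.5 percentage points covers them all (Tuesday's / Friday's / Wednesday's / all alike)
- amount of self-condensation product at the end, in percent of the starting material charged, Tuesday's
- amount of self-condensation product at the end, in percent of the starting material charged, Friday's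
- amount of self-condensation product at the end, in percent of the starting material charged, Wednesday's

Work with the fraction left, f, of the charged starting material, and call V and P the shares held by self-condensation product and target. At the last readings V stands at 33.9 %, 35.4 % and 32.9 % while second substrate goes from 0.020 M to 0.044 M, so leave second substrate out of the rate of V, and take that rate as second order in starting material, κ times f squared. If the reciprocal of f rises straight, the area under f squared up to time t is exactly t f, so V = κ t f. Those last readings then give the self-condensation constant κ = 0.0151 min⁻¹, a reading with their scatter.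

Tuesday's has the red charges, and red target climbs nearly straight, a zero-order drain, so carry it to P = 32.4 % at the end, an estimate on which the bounds below rest, as they rest on κ. Here κ t = 1.36. With no target, f + V is the whole charge, and V = κ t f gives a first ceiling of 57.6 %. The drain bends the reciprocal of f upward, so the area exceeds t f, and taking P out of the balance gives a floor of 38.9 %. Since f itself lies under its straight chord, using that chord lowers the ceiling to 52.8 %.

The forecast names Wednesday's highest, with 43 % for Tuesday's, 32 % for Friday's and 44 % for Wednesday's, arguing of Friday's that “slow feed keeps starting material low while target continues”. Its Tuesday's figure lies inside the bracket.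

Tuesday's gives 43.1 %, inside the bracket, Friday's 32.8 % and Wednesday's 46.2 %, so Wednesday's is highest.

    starting material + free enzyme ⇌ first complex (K = 1800 M⁻¹, k = 1.30 × 10⁷ M⁻¹ h⁻¹)
    first complex → loaded enzyme + first product (k = 1.20 × 10⁵ h⁻¹)
    second substrate + loaded enzyme ⇌ second complex (K = 180 M⁻¹, k = 9.90 × 10⁵ M⁻¹ h⁻¹)
    second complex → free enzyme + target (k = 3400 h⁻¹)
    2 starting material → self-condensation product (k = 22.0 M⁻¹ h⁻¹)

Wednesday's ends with target at 27.6 % against Tuesday's 31.9 %. Friday's f falls from 73.7 % at the end of the feed to 35.7 % at 1.50 h. Over those 50.0 min, κ and the same two bounds put the gain in V between 20 points and 23 points, and Friday's self-condensation product rose by 21 points.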